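**Plan**
- After the two B-ring silyl groups are removed, ring C (the pyran) is cut at two bonds at once, C4–C4a and O1–C2. This gives 3,5-dimethoxy-4-prenylphenol (ring A) and a 2-arylacrolein (C2, C3, C4 and ring B).
- Enabling feature: O1–C8a–C4a–C4–C3–C2 of ring C is the closed form of a 1-oxatriene (ortho-quinone methide). Ring A without ring C is symmetric about the C8a···C6 axis, so C4a and C8 are equivalent. Each is activated by the OH and both OMe groups, and the para carbon C6 is blocked by the prenyl group.
- The phenol is cut at C6–prenyl (directed lithiation of 1,3-dimethoxybenzene) and at C8a–O (C–H borylation, then oxidation). The enal is cut at C3–C1' (Suzuki coupling), and its CHO (C4) comes from allylic oxidation of a methyl group.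
- Forward: rings A and B are bought. Ring C is the only ring made and it closes last, by boron-templated ortho-hydroxyalkylation, quinone methide formation and oxa-6π electrocyclisation in one flask. The boron tether enters and leaves in that step.
- Stereochemistry: the target has no stereocentre, C3=C4 is a ring alkene, and the prenyl alkene is not stereogenic.

Key step: step 6

Remark: atom numbers follow the isoflavene convention (O1, C2, C3, C4, C4a, C5–C8, C8a; ring B primed). "Prenyl" means 3-methylbut-2-en-1-yl and TIPS means triisopropylsilyl.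

**Step 1**
Reactants: 1 1,3-dimethoxybenzene; 2 prenyl bromide (1-bromo-3-methylbut-2-ene)
Product: 4 1,3-dimethoxy-2-prenylbenzene, via 2,6-dimethoxyphenyllithium 3 (not isolated)
Conditions: n-BuLi, THF, 0 °C to rt; then 2, 0 °C to rt
Reagents that add atoms: n-butyllithium [Li]CCCC (lithium of 3 only)
Why: In this directed ortho-metalation the two methoxy groups together direct lithiation to C2 alone, and the aryllithium displaces the primary allylic bromide at its unhindered CH2 terminus (SN2).

**Step 2**
Reactants: 4 1,3-dimethoxy-2-prenylbenzene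
Product: 6 3,5-dimethoxy-4-prenylphenol, via aryl pinacol boronate 5 (not isolated)
Conditions: [Ir(OMe)(cod)]2 (cat.), dtbpy (cat.), B2pin2 (0.55 equiv), THF, 65 °C; then aq. NaOH, 30 % H2O2, 0 °C
Reagents that add atoms: bis(pinacolato)diboron CC1(C)OB(OC1(C)C)B1OC(C)(C)C(C)(C)O1 (Bpin of 5 only); hydrogen peroxide OO (phenol oxygen of 6)
Why: Sterically governed iridium-catalysed aromatic C–H borylation reaches only C5–H, the one ring C–H without an ortho substituent, and basic peroxide then turns C–B into C–O by 1,2-aryl migration without touching the unactivated trisubstituted alkene.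

**Step 3**
Reactants: 7 4-bromoresorcinol (4-bromobenzene-1,3-diol)
Product: 8 1-bromo-2,4-bis(triisopropylsilyloxy)benzene
Conditions: TIPSCl, imidazole, DMF, rt
Reagents that add atoms: triisopropylsilyl chloride CC(C)[Si](Cl)(C(C)C)C(C)C
Why: This is a standard imidazole-promoted silylation of phenols, and TIPS is chosen because aryl TIPS ethers withstand aqueous phosphate base, hot SeO2 and hot acetic acid yet are cleaved by fluoride without acid.

**Step 4**
Reactants: 8 1-bromo-2,4-bis(triisopropylsilyloxy)benzene; 9 isopropenylboronic acid pinacol ester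
Product: 10 1-(prop-1-en-2-yl)-2,4-bis(triisopropylsilyloxy)benzene
Conditions: Pd(OAc)2 (cat.), SPhos (cat.), K3PO4, toluene/H2O, 80 °C
Reagents that add atoms: none
Why: In this Suzuki–Miyaura coupling the bulky, electron-rich biarylphosphine handles the electron-rich, ortho-hindered aryl bromide.

**Step 5**
Reactants: 10 1-(prop-1-en-2-yl)-2,4-bis(triisopropylsilyloxy)benzene
Product: 12 2-[2,4-bis(triisopropylsilyloxy)phenyl]prop-2-enal, via allylic alcohol 11 (not isolated)
Conditions: SeO2, 1,4-dioxane, 80–100 °C; product used soon after filtration through silica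
Reagents that add atoms: selenium dioxide O=[Se]=O
Why: The Riley allylic oxidation (ene reaction, [2,3]-sigmatropic shift, further oxidation of 11) is known for α-methylstyrenes, and 10 offers only one allylic position.

**Step 6**
Reactants: 6 3,5-dimethoxy-4-prenylphenol; 12 2-[2,4-bis(triisopropylsilyloxy)phenyl]prop-2-enal
Product: 16 3-[2,4-bis(triisopropylsilyloxy)phenyl]-5,7-dimethoxy-6-prenyl-2H-chromene, via aryl boronate 13 (not isolated), via benzodioxaborin 14 (not isolated), via ortho-quinone methide 15 (not isolated)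
Conditions: PhB(OH)2 (1.1 equiv), AcOH, toluene, reflux, Dean–Stark; 12 added slowly, BHT (trace)
Reagents that add atoms: phenylboronic acid OB(O)c1ccccc1 (PhB unit of 13 and 14 only; none of its atoms remains in 16)
Why: Phenol 6 and PhB(OH)2 condense to the aryl boronate 13, whose boron binds the aldehyde oxygen of 12 and delivers the ortho carbon to the carbonyl carbon through a six-membered transition state (boron-templated ortho-hydroxyalkylation, C4–C4a bond), the adduct being held as the temporary ring 14. At reflux 14 expels PhBO in a retro-[4+2] cleavage and gives the ortho-quinone methide 15, the 1-oxatriene O1=C8a–C4a=C4–C3=C2, which closes ring C by a thermal disrotatory oxa-6π electrocyclisation (O1–C2 bond) driven by the return of aromaticity to ring A. The closest known reaction type is the phenylboronic acid mediated chromenylation of phenols with α,β-unsaturated aldehydes, a formal [3+3] annulation. No stereocentre is created (C4 of 14 is racemic and becomes sp2 again) and the C3=C4 alkene can only be the ring alkene. Site selectivity is settled by the substrate, since both ortho carbons of 6 are equivalent and the para carbon carries the prenyl group; 1,2- over 1,4-attack on the β-unsubstituted enal is secured by the boron template, for which conjugate delivery would need an eight-membered transition state, and the Z geometry of 15 that closure needs is favoured because the C5 methoxy group pushes the propenyl arm to the carbonyl side. The prenyl alkene has only methoxy neighbours and O2' is silylated, so chroman or pterocarpan-type closures cannot compete in the weak acid.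

**Step 7**
Reactants: 16 3-[2,4-bis(triisopropylsilyloxy)phenyl]-5,7-dimethoxy-6-prenyl-2H-chromene
Product: 17 dehydroglyasperin D
Conditions: TBAF, AcOH (slight excess over TBAF), degassed THF, 0 °C, argon
Reagents that add atoms: none
Why: Fluoride cleaves the aryl silyl ethers, and the acetic acid buffer avoids both free phenoxide (air oxidation of the resorcinol) and strong acid (closure of 2'-OH on C4), either of which could damage the isoflav-3-ene.

**Compound list**
1 | 1,3-dimethoxybenzene | COc1cccc(OC)c1 | starting material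
2 | prenyl bromide (1-bromo-3-methylbut-2-ene) | CC(C)=CCBr | starting material
3 | 2,6-dimethoxyphenyllithium | [Li]c1c(OC)cccc1OC | intermediate (not isolated)
4 | 1,3-dimethoxy-2-(3-methylbut-2-en-1-yl)benzene | COc1cccc(OC)c1CC=C(C)C | intermediate
5 | 2-[3,5-dimethoxy-4-(3-methylbut-2-en-1-yl)phenyl]-4,4,5,5-tetramethyl-1,3,2-dioxaborolane | COc1cc(B2OC(C)(C)C(C)(C)O2)cc(OC)c1CC=C(C)C | intermediate (not isolated)
6 | 3,5-dimethoxy-4-(3-methylbut-2-en-1-yl)phenol | COc1cc(O)cc(OC)c1CC=C(C)C | intermediate
7 | 4-bromobenzene-1,3-diol | Oc1ccc(Br)c(O)c1 | starting material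
8 | 1-bromo-2,4-bis(triisopropylsilyloxy)benzene | Brc1ccc(O[Si](C(C)C)(C(C)C)C(C)C)cc1O[Si](C(C)C)(C(C)C)C(C)C | intermediate
9 | 4,4,5,5-tetramethyl-2-(prop-1-en-2-yl)-1,3,2-dioxaborolane | C=C(C)B1OC(C)(C)C(C)(C)O1 | starting material
10 | 1-(prop-1-en-2-yl)-2,4-bis(triisopropylsilyloxy)benzene | C=C(C)c1ccc(O[Si](C(C)C)(C(C)C)C(C)C)cc1O[Si](C(C)C)(C(C)C)C(C)C | intermediate
11 | 2-[2,4-bis(triisopropylsilyloxy)phenyl]prop-2-en-1-ol | OCC(=C)c1ccc(O[Si](C(C)C)(C(C)C)C(C)C)cc1O[Si](C(C)C)(C(C)C)C(C)C | intermediate (not isolated)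
12 | 2-[2,4-bis(triisopropylsilyloxy)phenyl]prop-2-enal | O=CC(=C)c1ccc(O[Si](C(C)C)(C(C)C)C(C)C)cc1O[Si](C(C)C)(C(C)C)C(C)C | intermediate
13 | 3,5-dimethoxy-4-prenylphenyl hydrogen phenylboronate | COc1cc(OB(O)c2ccccc2)cc(OC)c1CC=C(C)C | intermediate (not isolated)
14 | 4-{1-[2,4-bis(triisopropylsilyloxy)phenyl]ethenyl}-5,7-dimethoxy-6-prenyl-2-phenyl-4H-1,3,2-benzodioxaborin (racemic at C4) | COc1cc2OB(c3ccccc3)OC(C(=C)c3ccc(O[Si](C(C)C)(C(C)C)C(C)C)cc3O[Si](C(C)C)(C(C)C)C(C)C)c2c(OC)c1CC=C(C)C | intermediate (not isolated)
15 | (6Z)-6-{2-[2,4-bis(triisopropylsilyloxy)phenyl]prop-2-en-1-ylidene}-3,5-dimethoxy-4-prenylcyclohexa-2,4-dien-1-one | O=C1C=C(OC)C(CC=C(C)C)=C(OC)/C1=C/C(=C)c1ccc(O[Si](C(C)C)(C(C)C)C(C)C)cc1O[Si](C(C)C)(C(C)C)C(C)C | intermediate (not isolated)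
16 | 3-[2,4-bis(triisopropylsilyloxy)phenyl]-5,7-dimethoxy-6-(3-methylbut-2-en-1-yl)-2H-chromene | COc1cc2c(c(OC)c1CC=C(C)C)C=C(c1ccc(O[Si](C(C)C)(C(C)C)C(C)C)cc1O[Si](C(C)C)(C(C)C)C(C)C)CO2 | intermediate
17 | dehydroglyasperin D, 4-[5,7-dimethoxy-6-(3-methylbut-2-en-1-yl)-2H-chromen-3-yl]benzene-1,3-diol | COc1cc2c(c(OC)c1CC=C(C)C)C=C(c1ccc(O)cc1O)CO2 | target

**Step count**
Total steps: 7. Longest linear sequence: 5 (steps 3, 4, 5, 6, 7; 7 → 8 → 10 → 12 → 16 → 17).

**Steps most likely to fail**

1. **Step 6.** The β-unsubstituted 2-arylacrolein may be used up by hetero-Diels–Alder self-dimerisation, by polymerisation or by conjugate attack of the phenol before the templated 1,2-addition occurs. The quinone methide may also be intercepted by a second phenol.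
 - The fallback closes ring C at C3=C4 by metathesis. It sets out from 6 and 12 and comes back at 16.
 - Phenol 6 would be ortho-formylated (MgCl2, Et3N, paraformaldehyde, MeCN, reflux; Casnati–Skattebøl formylation) to 6-hydroxy-2,4-dimethoxy-3-prenylbenzaldehyde F1.
 - Enal 12 would be reduced under Luche conditions (NaBH4, CeCl3, MeOH, 0 °C) to the allylic alcohol 11, now isolated.
 - Mitsunobu etherification (PPh3, DIAD, THF) would join F1 and 11 to the aryl 2-arylallyl ether aldehyde F2.
 - Wittig methylenation (Ph3P=CH2, THF) would give the styrene diene F3.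
 - Ring-closing metathesis (second-generation Grubbs catalyst, CH2Cl2, 40 °C) would then give 16. The trisubstituted prenyl alkene is the slowest partner.

2. **Step 5.** The electron-rich styrene may degrade under hot SeO2, the oxidation may stall at the alcohol stage, or the enal may polymerise during the long heating.
 - The fallback brings C2 in as formaldehyde instead of oxidising a methyl group. It sets out from 8 and comes back at 12.
 - Suzuki–Miyaura coupling of 8 with commercial (E)-2-ethoxyvinylboronic acid pinacol ester would give the (E)-aryl enol ether F4.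
 - Mild hydrolysis (dilute HCl, THF, rt) would give 2-[2,4-bis(triisopropylsilyloxy)phenyl]acetaldehyde F5.
 - Organocatalytic Mannich–elimination α-methylenation (aq. CH2O, pyrrolidine and propionic acid as catalysts, i-PrOH, 45 °C) would give 12 at low temperature.

3. **Step 2.** The iridium hydride and boryl species may engage the prenyl alkene (hydroboration, or migration of the double bond into conjugation), or the catalyst may be slowed by alkene binding so that conversion stays incomplete.
 - The fallback starts with the phenol oxygen already in place and introduces the prenyl group last. It sets out from prenyl bromide 2 and comes back at 6.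
 - Commercial 3,5-dimethoxyphenol would be silylated (TIPSCl, imidazole, DMF) to (3,5-dimethoxyphenoxy)triisopropylsilane F6.
 - Directed lithiation (n-BuLi, THF, 0 °C) should occur between the two methoxy groups, because the bulky silyloxy group is a poor director, to give the aryllithium F7.
 - F7 would be alkylated with 2 to [3,5-dimethoxy-4-prenylphenoxy]triisopropylsilane F8.
 - TBAF (THF, 0 °C) would then release 6.

**Further compounds**
F1 | step 6 | 6-hydroxy-2,4-dimethoxy-3-(3-methylbut-2-en-1-yl)benzaldehyde | COc1cc(O)c(C=O)c(OC)c1CC=C(C)C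
F2 | step 6 | 6-{2-[2,4-bis(triisopropylsilyloxy)phenyl]prop-2-en-1-yloxy}-2,4-dimethoxy-3-prenylbenzaldehyde | COc1cc(OCC(=C)c2ccc(O[Si](C(C)C)(C(C)C)C(C)C)cc2O[Si](C(C)C)(C(C)C)C(C)C)c(C=O)c(OC)c1CC=C(C)C
F3 | step 6 | 1-{2-[2,4-bis(triisopropylsilyloxy)phenyl]prop-2-en-1-yloxy}-2-ethenyl-3,5-dimethoxy-4-prenylbenzene | COc1cc(OCC(=C)c2ccc(O[Si](C(C)C)(C(C)C)C(C)C)cc2O[Si](C(C)C)(C(C)C)C(C)C)c(C=C)c(OC)c1CC=C(C)C
F4 | step 5 | 1-[(E)-2-ethoxyethenyl]-2,4-bis(triisopropylsilyloxy)benzene | CCO/C=C/c1ccc(O[Si](C(C)C)(C(C)C)C(C)C)cc1O[Si](C(C)C)(C(C)C)C(C)C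
F5 | step 5 | 2-[2,4-bis(triisopropylsilyloxy)phenyl]acetaldehyde | O=CCc1ccc(O[Si](C(C)C)(C(C)C)C(C)C)cc1O[Si](C(C)C)(C(C)C)C(C)C
F6 | step 2 | (3,5-dimethoxyphenoxy)triisopropylsilane | COc1cc(OC)cc(O[Si](C(C)C)(C(C)C)C(C)C)c1
F7 | step 2 | 2,6-dimethoxy-4-(triisopropylsilyloxy)phenyllithium | [Li]c1c(OC)cc(O[Si](C(C)C)(C(C)C)C(C)C)cc1OC
F8 | step 2 | [3,5-dimethoxy-4-(3-methylbut-2-en-1-yl)phenoxy]triisopropylsilane | COc1cc(O[Si](C(C)C)(C(C)C)C(C)C)cc(OC)c1CC=C(C)C
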